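In ring A the ether oxygen O1 sits on C8a and the carbonyl carbon C4 on the adjacent C4a, whose other neighbour, C5, bears oxygen. This ortho O/C(=O) pattern can be installed in one stroke by an aryne spanning C4a and C8a, biased by the C5 alkoxy substituent. The route therefore disconnects O1–C8a and C4–C4a together. Insertion of the aryne into the carboxyl C–O bond of an arylpropiolic acid forms both bonds and delivers the whole carbon skeleton as an open ortho-hydroxyaryl ynone. The aryne precursor is a MOM-protected, prenylated ortho-trimethylsilylaryl triflate made from phloroglucinol; the acid comes from 2,4-dihydroxybenzaldehyde.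

Key step: step 9

Remark: prenyl = 3-methylbut-2-en-1-yl, MOM = methoxymethyl, TIPS = triisopropylsilyl; the target has no stereocenter, and the double-bond geometry of the transient enaminone 22 is immaterial because it is lost on ring closure.

Step 1
Reactants: 1 phloroglucinol
Product: 2 3,5-bis(methoxymethoxy)phenol
Conditions: MOMCl (2.0 equiv), i-Pr2NEt (2.5 equiv), THF, 0 °C → rt; chromatography
Reagents that add atoms: chloromethyl methyl ether (MOMCl), COCCl
Why: Base-mediated O-alkylation of the phenol (Williamson-type acetal formation) run with two equivalents, so the bis-ether should be the main member of a statistical mixture and is separated from the mono- and tris-ethers at the cheapest point of the route.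

Step 2
Reactants: 2 3,5-bis(methoxymethoxy)phenol
Product: 3 [3,5-bis(methoxymethoxy)phenoxy]triisopropylsilane
Conditions: TIPSCl, imidazole, DMF, rt
Reagents that add atoms: triisopropylsilyl chloride, CC(C)[Si](Cl)(C(C)C)C(C)C
Why: Imidazole-promoted O-silylation of the remaining phenol; the bulky silyl ether is inert to n-BuLi and shields its own ortho positions in the next step.

Step 3
Reactants: 3 [3,5-bis(methoxymethoxy)phenoxy]triisopropylsilane; 4 prenyl bromide
Product: 7 3,5-bis(methoxymethoxy)-4-(3-methylbut-2-en-1-yl)phenol, via aryllithium 5 (not isolated), via prenylated silyl ether 6 (not isolated)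
Conditions: n-BuLi (1.05 equiv), THF, 0 °C; prenyl bromide (0.95 equiv), −78 °C → rt; TBAF (1.5 equiv), rt; aq. NH4Cl
Reagents that add atoms: none
Why: Directed ortho-metalation at the only carbon flanked by two MOM ethers gives 5, SN2 alkylation with the primary allylic bromide (kept limiting so that none is left to O-alkylate the phenoxide) gives 6, and fluoride then cleaves the Si–O bond to free the phenol.

Step 4
Reactants: 7 3,5-bis(methoxymethoxy)-4-(3-methylbut-2-en-1-yl)phenol
Product: 8 2-bromo-3,5-bis(methoxymethoxy)-4-(3-methylbut-2-en-1-yl)phenol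
Conditions: NBS (1.0 equiv), CH2Cl2, −78 °C
Reagents that add atoms: N-bromosuccinimide, O=C1CCC(=O)N1Br
Why: Electrophilic aromatic bromination in which the free phenol ring with three oxygen donors should react far faster than the trisubstituted alkene, and since the two open ring positions are equivalent and both ortho to OH, one equivalent of reagent should give a single mono-bromide.

Step 5
Reactants: 8 2-bromo-3,5-bis(methoxymethoxy)-4-(3-methylbut-2-en-1-yl)phenol
Product: 12 3,5-bis(methoxymethoxy)-4-(3-methylbut-2-en-1-yl)-2-(trimethylsilyl)phenyl trifluoromethanesulfonate, via trimethylsilyl ether 9 (not isolated), via aryllithium 10 (not isolated), via lithium silylphenoxide 11 (not isolated)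
Conditions: HMDS, THF, 65 °C, then evaporate; n-BuLi, THF, −100 → −78 °C; Tf2O, −78 °C
Reagents that add atoms: hexamethyldisilazane, C[Si](C)(C)N[Si](C)(C)C; trifluoromethanesulfonic anhydride, O=S(=O)(OS(=O)(=O)C(F)(F)F)C(F)(F)F
Why: O-silylation, bromine–lithium exchange and a 1,3 O→C silyl shift (retro-Brook rearrangement) move the trimethylsilyl group onto the carbon next to the phenoxide, which is triflated in the same flask; this is the standard entry to ortho-silylaryl triflates, and exchange at −100 °C is much faster than any attack on the prenyl or MOM groups.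

Step 6
Reactants: 13 2,4-dihydroxybenzaldehyde
Product: 14 2,4-bis(methoxymethoxy)benzaldehyde
Conditions: MOMCl (3 equiv), i-Pr2NEt (4 equiv), CH2Cl2, 0 °C → reflux
Reagents that add atoms: chloromethyl methyl ether (MOMCl), COCCl
Why: Exhaustive O-alkylation of both phenols, with excess reagent and warming because the 2-OH is hydrogen-bonded to the aldehyde.

Step 7
Reactants: 14 2,4-bis(methoxymethoxy)benzaldehyde
Product: 15 1-(2,2-dibromoethenyl)-2,4-bis(methoxymethoxy)benzene
Conditions: CBr4 (2 equiv), PPh3 (4 equiv), Et3N (1 equiv), CH2Cl2, 0 °C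
Reagents that add atoms: carbon tetrabromide, BrC(Br)(Br)Br
Why: Corey–Fuchs dibromo-olefination (Wittig reaction of the ylide Ph3P=CBr2 formed in the flask), with Et3N buffering traces of HBr so that the MOM acetals survive.

Step 8
Reactants: 15 1-(2,2-dibromoethenyl)-2,4-bis(methoxymethoxy)benzene
Product: 18 3-[2,4-bis(methoxymethoxy)phenyl]prop-2-ynoic acid, via lithium acetylide 16 (not isolated), via lithium carboxylate 17 (not isolated)
Conditions: n-BuLi (2.1 equiv), THF, −78 °C; CO2, −78 °C → rt; cold 1 M HCl to pH 2, immediate extraction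
Reagents that add atoms: carbon dioxide, O=C=O
Why: Second stage of the Corey–Fuchs homologation, in which exchange/elimination and deprotonation by two equivalents of n-BuLi give acetylide 16 that adds to CO2; brief cold acidification frees the acid without cleaving the aryl MOM ethers.

Step 9
Reactants: 12 3,5-bis(methoxymethoxy)-4-(3-methylbut-2-en-1-yl)-2-(trimethylsilyl)phenyl trifluoromethanesulfonate (1.3 equiv); 18 3-[2,4-bis(methoxymethoxy)phenyl]prop-2-ynoic acid
Product: 21 1-[6-hydroxy-2,4-bis(methoxymethoxy)-3-(3-methylbut-2-en-1-yl)phenyl]-3-[2,4-bis(methoxymethoxy)phenyl]prop-2-yn-1-one, via cesium carboxylate 19 (not isolated), via aryne 20 (not isolated)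
Conditions: CsF (3 equiv), THF (0.03 M), sealed tube, 100 °C, stopped when 18 is consumed; pH 5 buffer
Reagents that add atoms: none
Why: Fluoride removes the trimethylsilyl group of 12 and triflate departs, releasing aryne 20, whose triple bond spans the future C4a and C8a; carboxylate 19 adds through oxygen to C8a. The aryl anion left at C4a attacks the neighbouring ester carbonyl, and the resulting four-membered alkoxide opens to the ortho-acyl phenoxide, so O1–C8a and C4–C4a are made in one operation by an anionic-Fries-like 1,3-acyl shift. The closest known reaction type is the fluoride-induced insertion of arynes into the C–O bond of carboxylic acids, which gives ortho-hydroxyaryl ketones. No ring is closed (the four-membered ring is only a transient intermediate) and no stereocenter is formed. The step needs attack at C8a and not at C4a, which the inductively withdrawing MOM-oxygen on C5 (stabilizing charge at C4a) and the lower hindrance at C8a (flanked only by the H-bearing C8) should secure. It also needs acyl transfer to outrun protonation of the aryl anion and closure onto the ynone, which high dilution, heat, return of the acid proton to the phenoxide (giving a hydrogen-bonded, weakly nucleophilic phenol) and the electron-rich ring B on the alkyne should favour; the prenyl chain on C6 is held away from the aryne bond by C5, ruling out an internal ene reaction, and the acetals are untouched by CsF.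

Step 10
Reactants: 21 1-[6-hydroxy-2,4-bis(methoxymethoxy)-3-(3-methylbut-2-en-1-yl)phenyl]-3-[2,4-bis(methoxymethoxy)phenyl]prop-2-yn-1-one
Product: 23 2-[2,4-bis(methoxymethoxy)phenyl]-5,7-bis(methoxymethoxy)-6-(3-methylbut-2-en-1-yl)-4H-chromen-4-one, via enaminone 22 (not isolated)
Conditions: Et2NH (5 equiv), EtOH, reflux
Reagents that add atoms: none
Why: Conjugate addition of the secondary amine gives enaminone 22, and addition–elimination by the phenol oxygen at the β-carbon expels the amine, which can only form the six-membered pyranone (net 6-endo closure) and avoids the 5-exo aurone pathway of simple base-mediated cyclization.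

Step 11
Reactants: 23 2-[2,4-bis(methoxymethoxy)phenyl]-5,7-bis(methoxymethoxy)-6-(3-methylbut-2-en-1-yl)-4H-chromen-4-one
Product: 26 2-[2,4-bis(methoxymethoxy)phenyl]-3-hydroxy-5,7-bis(methoxymethoxy)-6-(3-methylbut-2-en-1-yl)-4H-chromen-4-one, via 3-lithioflavone 24 (not isolated), via lithium borate 25 (not isolated)
Conditions: LiN(i-Pr)2 (1.5 equiv), THF, −78 °C; B(OMe)3, −78 → 0 °C; 30% H2O2, 1 M aq. NaOH, 0 °C; aq. NH4Cl
Reagents that add atoms: hydrogen peroxide, OO (source of the C3 oxygen)
Why: The amide base removes the vinylic C3–H, which is acidified by the adjacent C4 carbonyl and by chelation of lithium, the 3-lithio species is borylated, and alkaline peroxide effects the boron-to-oxygen 1,2-shift (arylboronate oxidation) under conditions that do not epoxidize the isolated prenyl alkene.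

Step 12
Reactants: 26 2-[2,4-bis(methoxymethoxy)phenyl]-3-hydroxy-5,7-bis(methoxymethoxy)-6-(3-methylbut-2-en-1-yl)-4H-chromen-4-one
Product: 27 2-(2,4-dihydroxyphenyl)-3,5,7-trihydroxy-6-(3-methylbut-2-en-1-yl)-4H-chromen-4-one
Conditions: 3 M aq. HCl–MeOH (1:5), 45 °C, stopped at full cleavage
Reagents that add atoms: none
Why: Acid-catalysed acetal exchange with methanol removes the four aryl MOM ethers as dimethoxymethane, and dilute acid with mild warming should leave the ortho-prenyl phenol uncyclized.

Compound list
1 | phloroglucinol (benzene-1,3,5-triol) | Oc1cc(O)cc(O)c1 | starting material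
2 | 3,5-bis(methoxymethoxy)phenol | COCOc1cc(O)cc(OCOC)c1 | intermediate
3 | [3,5-bis(methoxymethoxy)phenoxy]triisopropylsilane | COCOc1cc(O[Si](C(C)C)(C(C)C)C(C)C)cc(OCOC)c1 | intermediate
4 | prenyl bromide (1-bromo-3-methylbut-2-ene) | CC(C)=CCBr | starting material
5 | [2,6-bis(methoxymethoxy)-4-(triisopropylsilyloxy)phenyl]lithium (formed in situ) | [Li]c1c(OCOC)cc(O[Si](C(C)C)(C(C)C)C(C)C)cc1OCOC | intermediate
6 | [3,5-bis(methoxymethoxy)-4-(3-methylbut-2-en-1-yl)phenoxy]triisopropylsilane (formed in situ) | CC(C)=CCc1c(OCOC)cc(O[Si](C(C)C)(C(C)C)C(C)C)cc1OCOC | intermediate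
7 | 3,5-bis(methoxymethoxy)-4-(3-methylbut-2-en-1-yl)phenol | CC(C)=CCc1c(OCOC)cc(O)cc1OCOC | intermediate
8 | 2-bromo-3,5-bis(methoxymethoxy)-4-(3-methylbut-2-en-1-yl)phenol | CC(C)=CCc1c(OCOC)cc(O)c(Br)c1OCOC | intermediate
9 | [2-bromo-3,5-bis(methoxymethoxy)-4-(3-methylbut-2-en-1-yl)phenoxy]trimethylsilane (formed in situ) | CC(C)=CCc1c(OCOC)cc(O[Si](C)(C)C)c(Br)c1OCOC | intermediate
10 | [2,4-bis(methoxymethoxy)-3-(3-methylbut-2-en-1-yl)-6-(trimethylsilyloxy)phenyl]lithium (formed in situ) | CC(C)=CCc1c(OCOC)cc(O[Si](C)(C)C)c([Li])c1OCOC | intermediate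
11 | lithium 3,5-bis(methoxymethoxy)-4-(3-methylbut-2-en-1-yl)-2-(trimethylsilyl)phenoxide (formed in situ) | CC(C)=CCc1c(OCOC)cc([O-])c([Si](C)(C)C)c1OCOC.[Li+] | intermediate
12 | 3,5-bis(methoxymethoxy)-4-(3-methylbut-2-en-1-yl)-2-(trimethylsilyl)phenyl trifluoromethanesulfonate | CC(C)=CCc1c(OCOC)cc(OS(=O)(=O)C(F)(F)F)c([Si](C)(C)C)c1OCOC | intermediate
13 | 2,4-dihydroxybenzaldehyde | O=Cc1ccc(O)cc1O | starting material
14 | 2,4-bis(methoxymethoxy)benzaldehyde | O=Cc1ccc(OCOC)cc1OCOC | intermediate
15 | 1-(2,2-dibromoethenyl)-2,4-bis(methoxymethoxy)benzene | BrC(Br)=Cc1ccc(OCOC)cc1OCOC | intermediate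
16 | {[2,4-bis(methoxymethoxy)phenyl]ethynyl}lithium (formed in situ) | [Li]C#Cc1ccc(OCOC)cc1OCOC | intermediate
17 | lithium 3-[2,4-bis(methoxymethoxy)phenyl]prop-2-ynoate (formed in situ) | [Li+].[O-]C(=O)C#Cc1ccc(OCOC)cc1OCOC | intermediate
18 | 3-[2,4-bis(methoxymethoxy)phenyl]prop-2-ynoic acid | OC(=O)C#Cc1ccc(OCOC)cc1OCOC | intermediate
19 | cesium 3-[2,4-bis(methoxymethoxy)phenyl]prop-2-ynoate (formed in situ) | [Cs+].[O-]C(=O)C#Cc1ccc(OCOC)cc1OCOC | intermediate
20 | 3,5-bis(methoxymethoxy)-4-(3-methylbut-2-en-1-yl)benzyne, triple bond between the former C–OTf and C–Si carbons (formed in situ) | CC(C)=CCC1=C(OCOC)C#CC=C1OCOC | intermediate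
21 | 1-[6-hydroxy-2,4-bis(methoxymethoxy)-3-(3-methylbut-2-en-1-yl)phenyl]-3-[2,4-bis(methoxymethoxy)phenyl]prop-2-yn-1-one | CC(C)=CCc1c(OCOC)cc(O)c(C(=O)C#Cc2ccc(OCOC)cc2OCOC)c1OCOC | intermediate
22 | 3-(diethylamino)-1-[6-hydroxy-2,4-bis(methoxymethoxy)-3-(3-methylbut-2-en-1-yl)phenyl]-3-[2,4-bis(methoxymethoxy)phenyl]prop-2-en-1-one (formed in situ; double-bond geometry not defined) | CC(C)=CCc1c(OCOC)cc(O)c(C(=O)C=C(N(CC)CC)c2ccc(OCOC)cc2OCOC)c1OCOC | intermediate
23 | 2-[2,4-bis(methoxymethoxy)phenyl]-5,7-bis(methoxymethoxy)-6-(3-methylbut-2-en-1-yl)-4H-chromen-4-one | CC(C)=CCc1c(OCOC)cc2oc(-c3ccc(OCOC)cc3OCOC)cc(=O)c2c1OCOC | intermediate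
24 | {2-[2,4-bis(methoxymethoxy)phenyl]-5,7-bis(methoxymethoxy)-6-(3-methylbut-2-en-1-yl)-4-oxo-4H-chromen-3-yl}lithium (formed in situ) | CC(C)=CCc1c(OCOC)cc2oc(-c3ccc(OCOC)cc3OCOC)c([Li])c(=O)c2c1OCOC | intermediate
25 | lithium {2-[2,4-bis(methoxymethoxy)phenyl]-5,7-bis(methoxymethoxy)-6-(3-methylbut-2-en-1-yl)-4-oxo-4H-chromen-3-yl}trimethoxyborate (formed in situ) | [Li+].CO[B-](OC)(OC)c1c(-c2ccc(OCOC)cc2OCOC)oc2cc(OCOC)c(CC=C(C)C)c(OCOC)c2c1=O | intermediate
26 | 2-[2,4-bis(methoxymethoxy)phenyl]-3-hydroxy-5,7-bis(methoxymethoxy)-6-(3-methylbut-2-en-1-yl)-4H-chromen-4-one | CC(C)=CCc1c(OCOC)cc2oc(-c3ccc(OCOC)cc3OCOC)c(O)c(=O)c2c1OCOC | intermediate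
27 | 2-(2,4-dihydroxyphenyl)-3,5,7-trihydroxy-6-(3-methylbut-2-en-1-yl)-4H-chromen-4-one | CC(C)=CCc1c(O)cc2oc(-c3ccc(O)cc3O)c(O)c(=O)c2c1O | target

Total step count: 12.
Longest linear sequence: 9 steps (steps 1–5, then 9–12, from phloroglucinol); the acid branch (steps 6–8) joins at step 9.

Steps most likely to fail

Step 9. The aryl anion at C4a may be protonated before it acylates, leaving the aryl ester. The propiolate may also lose CO2 on heating, or the product may close onto the ynone in both 5-exo and 6-endo senses under the basic conditions. The fallback sets out from phenol 7 and dibromoalkene 15 and comes back at ynone 21. Ortho-formylation of 7 with MgCl2, Et3N and paraformaldehyde in MeCN at reflux should give 6-hydroxy-2,4-bis(methoxymethoxy)-3-(3-methylbut-2-en-1-yl)benzaldehyde F1, since the two ortho positions of 7 are equivalent. Lithium acetylide 16 is made from 15 with n-BuLi as in step 8 and used in excess (2.5 equiv), because the phenol consumes one equivalent. It should add to the aldehyde to give racemic 1-[6-hydroxy-2,4-bis(methoxymethoxy)-3-(3-methylbut-2-en-1-yl)phenyl]-3-[2,4-bis(methoxymethoxy)phenyl]prop-2-yn-1-ol F2. MnO2 in CH2Cl2 at rt then oxidizes this benzylic, propargylic alcohol to 21 under neutral conditions that do not trigger ring closure.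

Step 11. The base may remove a proton elsewhere, at the benzylic-allylic CH2 of the prenyl group or at ring positions flanked by MOM ethers. The hindered C3 anion may also be captured slowly by the borate, so that 23 is returned or mixtures form. The fallback sets out from ynone 21 and comes back at flavonol 26. Semi-hydrogenation of 21 (H2, Pd/CaCO3 poisoned with Pb(OAc)2, quinoline, EtOAc) should give (Z)-1-[6-hydroxy-2,4-bis(methoxymethoxy)-3-(3-methylbut-2-en-1-yl)phenyl]-3-[2,4-bis(methoxymethoxy)phenyl]prop-2-en-1-one F3, leaving the trisubstituted prenyl alkene untouched. Algar–Flynn–Oyamada oxidation (30% H2O2, aq. NaOH, MeOH, 0 °C) then equilibrates the enone geometry through reversible oxa-Michael closure and should deliver 26 by oxidative cyclization. It is run cold because an oxygen substituent at C5 is known to favour the competing aurone pathway.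

Step 12. Acid may add the freed C5 or C7 hydroxyl across the prenyl double bond, closing a chroman ring, or hydrate that alkene before all four acetals are cleaved. The fallback sets out from 26 and comes back at 27. TMSOTf with 2,2'-bipyridyl in CH2Cl2 at 0 °C → rt is a non-protic exchange in which the bipyridyl captures each methoxymethyl cation. It should convert the aryl MOM ethers and the 3-OH into trimethylsilyl ethers, giving 2-[2,4-bis(trimethylsilyloxy)phenyl]-3,5,7-tris(trimethylsilyloxy)-6-(3-methylbut-2-en-1-yl)-4H-chromen-4-one F4. Water or K2CO3/MeOH at rt then hydrolyses the silyl ethers to 27 without exposing the prenyl phenol to Brønsted acid.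

Further compounds
F1 | step 9 | 6-hydroxy-2,4-bis(methoxymethoxy)-3-(3-methylbut-2-en-1-yl)benzaldehyde | CC(C)=CCc1c(OCOC)cc(O)c(C=O)c1OCOC
F2 | step 9 | racemic 1-[6-hydroxy-2,4-bis(methoxymethoxy)-3-(3-methylbut-2-en-1-yl)phenyl]-3-[2,4-bis(methoxymethoxy)phenyl]prop-2-yn-1-ol | CC(C)=CCc1c(OCOC)cc(O)c(C(O)C#Cc2ccc(OCOC)cc2OCOC)c1OCOC
F3 | step 11 | (Z)-1-[6-hydroxy-2,4-bis(methoxymethoxy)-3-(3-methylbut-2-en-1-yl)phenyl]-3-[2,4-bis(methoxymethoxy)phenyl]prop-2-en-1-one | CC(C)=CCc1c(OCOC)cc(O)c(C(=O)/C=C\c2ccc(OCOC)cc2OCOC)c1OCOC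
F4 | step 12 | 2-[2,4-bis(trimethylsilyloxy)phenyl]-3,5,7-tris(trimethylsilyloxy)-6-(3-methylbut-2-en-1-yl)-4H-chromen-4-one | CC(C)=CCc1c(O[Si](C)(C)C)cc2oc(-c3ccc(O[Si](C)(C)C)cc3O[Si](C)(C)C)c(O[Si](C)(C)C)c(=O)c2c1O[Si](C)(C)C
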